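**Retrosynthetic overview**
1. Ring order: the A ring is bought intact in acetophenone 1; the pyranone ring is closed next (1 → enaminone 2 → chromone 3); the B ring arrives last as aryl iodide 4.
2. Key disconnection (C2–C1'): C2 of chromone 3, normally the electrophilic β-carbon of the enone, is used with reversed polarity as the carbanion 5 (a β-acylvinyl anion, i.e. a d3, homoenolate-type synthon). It is joined to the electrophilic C–I carbon of 4 to give target 6.
3. Second disconnection (C2–C3 and O1–C2): C2 is a one-carbon unit from DMF-DMA, attached to the acetyl CH3 of 1 and closed onto the ortho phenol with loss of dimethylamine.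
4. Compound 6 has no stereocentre, so no stereocontrol step is needed.

Assumption: the target SMILES contains no stereocentre and no stereogenic double bond, so the "single enantiomer" is simply the achiral compound; 1, 4 and TMPZnCl·LiCl are taken as catalogue items.

**Route**

Step 1
Reactants: 1 1-(2-hydroxy-3,4,6-trimethoxyphenyl)ethan-1-one (2'-hydroxy-3',4',6'-trimethoxyacetophenone)
Product: 3 5,7,8-trimethoxy-4H-chromen-4-one, via enaminone 2 (not isolated)
Conditions: DMF-DMA (2 equiv), PhMe, 100 °C, 3 h; evaporate; then conc. HCl, CH2Cl2, 40 °C, 1 h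
Reagents that add atoms: N,N-dimethylformamide dimethyl acetal (DMF-DMA), COC(OC)N(C)C
Why: Amide-acetal condensation at the enolisable acetyl CH3 gives the (E)-enaminone, and acid then drives intramolecular oxa-Michael addition of the ortho phenol and β-elimination of dimethylamine (enaminone-to-chromone cyclisation); no stereocentre is formed.

Step 2
Reactants: 3 5,7,8-trimethoxy-4H-chromen-4-one; 4 4-iodo-1,2-dimethoxybenzene
Product: 6 isosinensetin, via chromon-2-ylzinc chloride 5 (not isolated)
Conditions: TMPZnCl·LiCl (1.2 equiv), THF, 25 °C, 1 h; then 4 (1.0 equiv), Pd(dba)2 (3 mol %), P(2-furyl)3 (6 mol %), 50 °C, 12 h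
Reagents that add atoms: none
Why: The hindered, non-nucleophilic zinc amide removes the most acidic vinylic proton (C2–H, α to the ring oxygen; no Mg Lewis acid is present to steer it to C3), and the resulting C2–Zn species, a β-acylvinyl anion that reverses the normal electrophilic character of C2, undergoes Negishi cross-coupling with the electrophilic aryl iodide; no stereocentre is formed.

**Compound list**
1 | 1-(2-hydroxy-3,4,6-trimethoxyphenyl)ethan-1-one | CC(=O)c1c(O)c(OC)c(OC)cc1OC | starting material
2 | (E)-3-(dimethylamino)-1-(2-hydroxy-3,4,6-trimethoxyphenyl)prop-2-en-1-one | CN(C)/C=C/C(=O)c1c(O)c(OC)c(OC)cc1OC | intermediate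
3 | 5,7,8-trimethoxy-4H-chromen-4-one | COc1cc(OC)c2c(=O)ccoc2c1OC | intermediate
4 | 4-iodo-1,2-dimethoxybenzene | COc1ccc(I)cc1OC | starting material
5 | chlorido(5,7,8-trimethoxy-4-oxo-4H-chromen-2-yl)zinc (LiCl complex) | COc1cc(OC)c2c(=O)cc([Zn]Cl)oc2c1OC | intermediate
6 | isosinensetin, 2-(3,4-dimethoxyphenyl)-5,7,8-trimethoxy-4H-chromen-4-one | COc1ccc(-c2cc(=O)c3c(OC)cc(OC)c(OC)c3o2)cc1OC | target

**Step count and risks**

Total step count: 2. Longest linear sequence: 2 (1 → 3 → 6). The route has only two steps, so both are ranked, and the two stages of step 2 are treated as separate failure points.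

Most likely to fail: step 2, zincation stage. The 5-OMe/C4=O pocket may hold the zinc amide and steer metalation to C3, or metalation of this electron-rich chromone may stall. The fallback sets out from 3 and comes back at 6, and it gives up the carbanion at C2. Pd(II)-catalysed conjugate addition of commercial (3,4-dimethoxyphenyl)boronic acid to 3 [Pd(TFA)2 (5 mol %), 2,2'-bipyridine (6 mol %), ClCH2CH2Cl/H2O, 60 °C] gives racemic 2-(3,4-dimethoxyphenyl)-5,7,8-trimethoxychroman-4-one F1. Its single stereocentre is erased when F1 is dehydrogenated with I2 (10 mol %) in DMSO at 120 °C to give 6.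

Second: step 2, coupling stage. Even if 5 forms cleanly (checked by iodine quench of an aliquot), the Negishi coupling with the electron-rich iodide 4 may be slow and lose 5 to protodezincation or homocoupling. The fallback sets out from 5 (made from 3 as in step 2) and comes back at 6, with the roles of nucleophile and electrophile exchanged. Compound 5 is quenched with I2 (THF, 0 °C) to give 2-iodo-5,7,8-trimethoxy-4H-chromen-4-one F2, which is isolated. F2 is then joined to (3,4-dimethoxyphenyl)boronic acid by Suzuki–Miyaura coupling [Pd(PPh3)4 (5 mol %), anhydrous K3PO4, dioxane, 90 °C]. Anhydrous base is used because C2 of F2 is a vinylogous acyl iodide.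

Third: step 1. DMF-DMA may O-methylate the phenol or condense sluggishly with the acetyl group, which is flanked by two ortho substituents. The fallback sets out from 1 and comes back at 3. Crossed Claisen formylation of the ketone enolate (NaH, HCO2Et, THF, 0 °C to rt) gives racemic 2-hydroxy-5,7,8-trimethoxychroman-4-one F3, the cyclic hemiacetal of the β-ketoaldehyde. F3 is dehydrated to 3 with catalytic conc. HCl in AcOH at 60 °C.

**Further compounds**
F1 | step 2 | rac-2-(3,4-dimethoxyphenyl)-5,7,8-trimethoxychroman-4-one | COc1ccc(C2CC(=O)c3c(OC)cc(OC)c(OC)c3O2)cc1OC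
F2 | step 2 | 2-iodo-5,7,8-trimethoxy-4H-chromen-4-one | COc1cc(OC)c2c(=O)cc(I)oc2c1OC
F3 | step 1 | rac-2-hydroxy-5,7,8-trimethoxychroman-4-one | COc1cc(OC)c2C(=O)CC(O)Oc2c1OC
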